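## Retrosynthetic overview

- The target is trans-(1R,2R)-1,2-bis[(2,2'-bithiophen-5-yl)ethynyl]cyclobutane. The strategy rests on cyclobutane carbon C1, which carries one exocyclic carbon and sits next to stereocentre C2. Such a four-membered ring is a cyclopentanone contracted by one carbon, with the extruded carbonyl carbon left on C1 as a carboxyl group.
- C1–C(sp) bond (last): nickel-catalysed decarboxylative alkynylation of the C1 redox-active ester with the bithienylethynylzinc reagent, entering trans to the C2 arm.
- Cyclobutane (the only ring formed): photochemical Wolff contraction of (S)-3-alkynyl-2-diazocyclopentanone in methanol, then base equilibration of the ester.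
- Diazo group at C2: deacylative diazo transfer on the enolate left by an enantioselective conjugate alkynylation of cyclopent-2-enone, which sets the stereocentre that is carried through. The alkyne comes from 2,2'-bithiophene-5-carbaldehyde.

Key step: step 5

Assumption: the sense of induction in step 2 follows the ligand antipode, and the antipode giving the (3R)-adduct is used; the tetrachlorophthalimide ester is chosen as redox-active ester because low-valent nickel reduces it more readily than the unsubstituted phthalimide ester.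

## Route

Step 1
Reactants: 1 2,2'-bithiophene-5-carbaldehyde
Product: 2 5-ethynyl-2,2'-bithiophene
Conditions: dimethyl (1-diazo-2-oxopropyl)phosphonate, K2CO3, MeOH, 0 °C → rt, dark
Reagents that add atoms: dimethyl (1-diazo-2-oxopropyl)phosphonate, CC(=O)C(=[N+]=[N-])P(=O)(OC)OC
Why: Seyferth–Gilbert homologation in the Ohira–Bestmann form, in which methanolysis frees the diazomethylphosphonate anion, this olefinates the aldehyde and the diazoalkene loses N2 with 1,2-H shift to the terminal alkyne under conditions mild enough for the electron-rich bithiophene.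

Step 2
Reactants: 2 5-ethynyl-2,2'-bithiophene; 3 cyclopent-2-en-1-one
Product: 7 trimethyl{[(3R)-3-[(2,2'-bithiophen-5-yl)ethynyl]cyclopent-1-en-1-yl]oxy}silane, via lithium acetylide 4 (not isolated), via dimethylalkynylalane 5 (not isolated), via aluminium enolate 6 (not isolated)
Conditions: n-BuLi, Et2O, −78 → 0 °C; Me2AlCl; then 3, Ni(acac)2 (5 mol%), C2-symmetric cyano-bis(oxazoline) ligand (6 mol%), t-BuOMe, 0 °C; then TMSOTf, −40 → 0 °C; non-aqueous work-up (Et3N, pentane, basic alumina)
Reagents that add atoms: trimethylsilyl trifluoromethanesulfonate, C[Si](C)(C)OS(=O)(=O)C(F)(F)F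
Why: Nickel-catalysed enantioselective conjugate addition of a dimethylaluminium acetylide to a cyclic enone, in which the chiral bis(oxazoline) ligand selects the enone face so that C3 should form as R, and O-silylation of the aluminium enolate by the silyl triflate stores the enolate regiochemistry at C1=C2.

Step 3
Reactants: 7 trimethyl{[(3R)-3-[(2,2'-bithiophen-5-yl)ethynyl]cyclopent-1-en-1-yl]oxy}silane
Product: 9 (3R)-3-[(2,2'-bithiophen-5-yl)ethynyl]-2-(trifluoroacetyl)cyclopentan-1-one, via lithium enolate 8 (not isolated)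
Conditions: MeLi, THF, 0 °C; then CF3CO2CH2CF3, −78 °C; aq. HCl work-up; crude used directly
Reagents that add atoms: 2,2,2-trifluoroethyl trifluoroacetate, O=C(OCC(F)(F)F)C(F)(F)F
Why: Methyllithium cleaves the O–Si bond to release the regiodefined lithium enolate without proton transfer, so the Claisen-type C-acylation (first half of the Danheiser detrifluoroacetylative diazo transfer) should occur only at C2, between the carbonyl and the stereocentre.

Step 4
Reactants: 9 (3R)-3-[(2,2'-bithiophen-5-yl)ethynyl]-2-(trifluoroacetyl)cyclopentan-1-one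
Product: 10 (3S)-3-[(2,2'-bithiophen-5-yl)ethynyl]-2-diazocyclopentan-1-one
Conditions: MsN3, Et3N, H2O (1 equiv), MeCN, rt, dark; aq. NaOH wash
Reagents that add atoms: methanesulfonyl azide, CS(=O)(=O)N=[N+]=[N-]
Why: Regitz-type deacylative diazo transfer, in which the enolised 1,3-diketone attacks the sulfonyl azide and the adduct fragments with loss of the trifluoroacetyl group as the N-acylsulfonamide, leaving the diazo group at C2 and the C3 centre untouched (its descriptor becomes S only through the change in priorities).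

Step 5
Reactants: 10 (3S)-3-[(2,2'-bithiophen-5-yl)ethynyl]-2-diazocyclopentan-1-one; 11 methanol
Product: 14 methyl (1R,2R)-2-[(2,2'-bithiophen-5-yl)ethynyl]cyclobutane-1-carboxylate, via cyclobutylidene ketene 12 (not isolated), via C1-epimeric ester mixture 13 (not isolated)
Conditions: hν (violet LED, about 420 nm), degassed MeOH–THF, 5–10 °C; then NaOMe (0.5 equiv), MeOH, rt; AcOH quench
Reagents that add atoms: none
Why: Excitation of the weak long-wavelength n→π* band of the diazoketone expels N2, and because the ring holds C=O and C=N2 s-cis the C1–C5 bond shifts to the diazo carbon in concert, giving cyclobutylidene ketene 12; this is the photochemical Wolff rearrangement, long used for ring contraction of cyclic 2-diazoketones with alcohol trapping. The cyclobutane is closed by this 1,2-alkyl shift (contraction of the five-membered ring, new bond between the former C5 and C2) and not by cyclisation of a chain. Methanol adds to the ketene and protonation of the ester enol gives the C1 epimers 13, which NaOMe should equilibrate to the trans (1R,2R) ester, so C1 is under thermodynamic control from the fixed C2 centre. The alkyne-bearing centre is a spectator, since it is neither the migrating carbon nor acidic, and its configuration from step 2 is carried over. The step needs the Wolff shift to outrun carbene O–H insertion and 1,2-H shift from C3, which the locked s-cis geometry favours, and it needs excitation of the diazo chromophore only, which light beyond the absorption edge of the ethynylbithiophene should secure. Any cis ester that remains is not lost, because C1 is planarised again in step 8.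

Step 6
Reactants: 14 methyl (1R,2R)-2-[(2,2'-bithiophen-5-yl)ethynyl]cyclobutane-1-carboxylate
Product: 15 (1R,2R)-2-[(2,2'-bithiophen-5-yl)ethynyl]cyclobutane-1-carboxylic acid
Conditions: LiOH·H2O, THF/MeOH/H2O, rt; then aq. HCl
Reagents that add atoms: lithium hydroxide, [Li+].[OH-]
Why: Ester saponification by hydroxide attack at the ester carbonyl, with any epimerisation at C1 running toward the same trans isomer and the propargylic C2 centre not acidic enough to be touched.

Step 7
Reactants: 15 (1R,2R)-2-[(2,2'-bithiophen-5-yl)ethynyl]cyclobutane-1-carboxylic acid; 16 N-hydroxytetrachlorophthalimide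
Product: 17 4,5,6,7-tetrachloro-1,3-dioxoisoindolin-2-yl (1R,2R)-2-[(2,2'-bithiophen-5-yl)ethynyl]cyclobutane-1-carboxylate
Conditions: N,N'-diisopropylcarbodiimide, DMAP (10 mol%), CH2Cl2, rt; filtration, short silica plug
Reagents that add atoms: none
Why: Carbodiimide (Steglich-type) esterification gives the redox-active ester needed for single-electron decarboxylation, without touching either stereocentre.

Step 8
Reactants: 17 4,5,6,7-tetrachloro-1,3-dioxoisoindolin-2-yl (1R,2R)-2-[(2,2'-bithiophen-5-yl)ethynyl]cyclobutane-1-carboxylate; 2 5-ethynyl-2,2'-bithiophene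
Product: 20 cardopatine [(1R,2R)-1,2-bis[(2,2'-bithiophen-5-yl)ethynyl]cyclobutane], via alkynylmagnesium chloride 18 (not isolated), via alkynylzinc chloride 19 (not isolated)
Conditions: 2 (slight excess over the base), i-PrMgCl, THF, 0 °C → rt; ZnCl2, rt; then 17, NiCl2·glyme (20 mol%), 4,4'-di-tert-butyl-2,2'-bipyridine (40 mol%), THF/DMF, rt, dark
Reagents that add atoms: none
Why: Nickel-catalysed decarboxylative Negishi-type alkynylation of a redox-active ester, in which the terminal alkyne is magnesiated by i-PrMgCl and transmetalated to zinc, electron transfer from low-valent nickel releases CO2 and the C1 cyclobutyl radical, the alkynylnickel species captures it on the face away from the C2 arm and reductive elimination forms the C(sp3)–C(sp) bond, so C1 should be set trans (R) under substrate control while C2 is untouched.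

## Compound list

1 | 2,2'-bithiophene-5-carbaldehyde | O=Cc1ccc(-c2cccs2)s1 | starting material
2 | 5-ethynyl-2,2'-bithiophene | C#Cc1ccc(-c2cccs2)s1 | intermediate
3 | cyclopent-2-en-1-one | O=C1C=CCC1 | starting material
4 | lithium (2,2'-bithiophen-5-yl)acetylide | [Li]C#Cc1ccc(-c2cccs2)s1 | intermediate
5 | [(2,2'-bithiophen-5-yl)ethynyl]dimethylaluminium | C[Al](C)C#Cc1ccc(-c2cccs2)s1 | intermediate
6 | dimethylaluminium (3R)-3-[(2,2'-bithiophen-5-yl)ethynyl]cyclopent-1-en-1-olate | C[Al](C)OC1=C[C@H](C#Cc2ccc(-c3cccs3)s2)CC1 | intermediate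
7 | trimethyl{[(3R)-3-[(2,2'-bithiophen-5-yl)ethynyl]cyclopent-1-en-1-yl]oxy}silane | C[Si](C)(C)OC1=C[C@H](C#Cc2ccc(-c3cccs3)s2)CC1 | intermediate
8 | lithium (3R)-3-[(2,2'-bithiophen-5-yl)ethynyl]cyclopent-1-en-1-olate | [Li]OC1=C[C@H](C#Cc2ccc(-c3cccs3)s2)CC1 | intermediate
9 | (3R)-3-[(2,2'-bithiophen-5-yl)ethynyl]-2-(trifluoroacetyl)cyclopentan-1-one (C2 epimers and enol tautomers) | O=C1CC[C@@H](C#Cc2ccc(-c3cccs3)s2)C1C(=O)C(F)(F)F | intermediate
10 | (3S)-3-[(2,2'-bithiophen-5-yl)ethynyl]-2-diazocyclopentan-1-one | O=C1CC[C@@H](C#Cc2ccc(-c3cccs3)s2)C1=[N+]=[N-] | intermediate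
11 | methanol | CO | starting material
12 | {(2S)-2-[(2,2'-bithiophen-5-yl)ethynyl]cyclobutylidene}methanone (ketene) | O=C=C1CC[C@H]1C#Cc1ccc(-c2cccs2)s1 | intermediate
13 | methyl (2R)-2-[(2,2'-bithiophen-5-yl)ethynyl]cyclobutane-1-carboxylate, mixture of C1 epimers | COC(=O)C1CC[C@H]1C#Cc1ccc(-c2cccs2)s1 | intermediate
14 | methyl (1R,2R)-2-[(2,2'-bithiophen-5-yl)ethynyl]cyclobutane-1-carboxylate | COC(=O)[C@@H]1CC[C@H]1C#Cc1ccc(-c2cccs2)s1 | intermediate
15 | (1R,2R)-2-[(2,2'-bithiophen-5-yl)ethynyl]cyclobutane-1-carboxylic acid | OC(=O)[C@@H]1CC[C@H]1C#Cc1ccc(-c2cccs2)s1 | intermediate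
16 | N-hydroxytetrachlorophthalimide (4,5,6,7-tetrachloro-2-hydroxyisoindoline-1,3-dione) | ON1C(=O)c2c(Cl)c(Cl)c(Cl)c(Cl)c2C1=O | starting material
17 | 4,5,6,7-tetrachloro-1,3-dioxoisoindolin-2-yl (1R,2R)-2-[(2,2'-bithiophen-5-yl)ethynyl]cyclobutane-1-carboxylate | O=C(ON1C(=O)c2c(Cl)c(Cl)c(Cl)c(Cl)c2C1=O)[C@@H]1CC[C@H]1C#Cc1ccc(-c2cccs2)s1 | intermediate
18 | [(2,2'-bithiophen-5-yl)ethynyl]magnesium chloride | Cl[Mg]C#Cc1ccc(-c2cccs2)s1 | intermediate
19 | [(2,2'-bithiophen-5-yl)ethynyl]zinc chloride | Cl[Zn]C#Cc1ccc(-c2cccs2)s1 | intermediate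
20 | cardopatine, (1R,2R)-1,2-bis[(2,2'-bithiophen-5-yl)ethynyl]cyclobutane | C(#C[C@@H]1CC[C@H]1C#Cc1ccc(-c2cccs2)s1)c1ccc(-c2cccs2)s1 | target

## Step count and risks

Total step count: 8. Longest linear sequence: 8 steps (1 → 2 → 7 → 9 → 10 → 14 → 15 → 17 → 20).

**Step 5 (photochemical Wolff contraction).** The ethynylbithiophene may take up part of the light or pass excitation energy on, so that nitrogen loss feeds carbene reduction, O–H insertion or oligomerisation instead of ketene formation. The fallback runs the ring contraction with a silyl group in place of the bithiophene, so that only the diazoketone absorbs, and attaches the bithiophene afterwards. It sets out from cyclopentenone 3 and rejoins the route at 14. The conditions of step 2 applied to (triisopropylsilyl)acetylene should give trimethyl{[(3R)-3-[(triisopropylsilyl)ethynyl]cyclopent-1-en-1-yl]oxy}silane F1. MeLi followed by CF3CO2CH2CF3 should give (3R)-2-(trifluoroacetyl)-3-[(triisopropylsilyl)ethynyl]cyclopentan-1-one F2, and MsN3/Et3N should then give (3S)-2-diazo-3-[(triisopropylsilyl)ethynyl]cyclopentan-1-one F3. Irradiation at 300–365 nm in MeOH, then NaOMe, should give methyl (1R,2R)-2-[(triisopropylsilyl)ethynyl]cyclobutane-1-carboxylate F4. Bu4NF buffered with AcOH in THF should give methyl (1R,2R)-2-ethynylcyclobutane-1-carboxylate F5, and Sonogashira coupling of F5 with 5-iodo-2,2'-bithiophene (PdCl2(PPh3)2, CuI, Et3N, THF, rt) should give 14.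

**Step 2 (enantioselective conjugate alkynylation with silyl trapping).** Facial discrimination on the flat five-membered enone with a heteroaryl acetylide may be poor, since the precedent is strongest for cyclohexenone. The enolate may also lose its regiochemical integrity before silylation. The fallback is a racemic but regiospecific conjugate alkynylation followed by classical resolution at the acid. It sets out from 2 and 3 and rejoins the route at 15. Alkynylzinc chloride 19, prepared from 2 as in step 8, is added to 3 with TMSOTf in Et2O/THF at −40 °C (silyl triflate-promoted conjugate addition of an alkynylzinc halide), which should give racemic trimethyl{[3-[(2,2'-bithiophen-5-yl)ethynyl]cyclopent-1-en-1-yl]oxy}silane F6. Steps 3 to 6 unchanged should then give, in turn, racemic 3-[(2,2'-bithiophen-5-yl)ethynyl]-2-(trifluoroacetyl)cyclopentan-1-one F7, racemic 3-[(2,2'-bithiophen-5-yl)ethynyl]-2-diazocyclopentan-1-one F8, racemic trans methyl 2-[(2,2'-bithiophen-5-yl)ethynyl]cyclobutane-1-carboxylate F9 and racemic trans 2-[(2,2'-bithiophen-5-yl)ethynyl]cyclobutane-1-carboxylic acid F10. Fractional crystallisation of F10 with the enantiomer of 1-phenylethylamine found in a two-run screen to precipitate the wanted acid should give 1-phenylethylammonium (1R,2R)-2-[(2,2'-bithiophen-5-yl)ethynyl]cyclobutane-1-carboxylate F11. Acidification of F11 gives 15.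

**Step 8 (decarboxylative alkynylation).** The rod-like alkynyl group at C2 shields little, so capture of the C1 radical may show low facial selectivity. The zinc acetylide may also attack the activated ester carbonyl before electron transfer. The fallback keeps the carboxyl carbon as the first alkyne carbon and sets C1 by thermodynamic control. It sets out from 14 and rejoins the route at 20. i-Bu2AlH in CH2Cl2 at −78 °C should give (1R,2R)-2-[(2,2'-bithiophen-5-yl)ethynyl]cyclobutane-1-carbaldehyde F12. Ohira–Bestmann homologation (K2CO3, MeOH), under which the α-carbon equilibrates to trans, should give 5-{[(1R,2R)-2-ethynylcyclobutyl]ethynyl}-2,2'-bithiophene F13. Sonogashira coupling of F13 with 5-iodo-2,2'-bithiophene (PdCl2(PPh3)2, CuI, Et3N, THF, rt) should give 20.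

## Further compounds

F1 | step 5 | trimethyl{[(3R)-3-[(triisopropylsilyl)ethynyl]cyclopent-1-en-1-yl]oxy}silane | C[Si](C)(C)OC1=C[C@H](C#C[Si](C(C)C)(C(C)C)C(C)C)CC1
F2 | step 5 | (3R)-2-(trifluoroacetyl)-3-[(triisopropylsilyl)ethynyl]cyclopentan-1-one | O=C1CC[C@@H](C#C[Si](C(C)C)(C(C)C)C(C)C)C1C(=O)C(F)(F)F
F3 | step 5 | (3S)-2-diazo-3-[(triisopropylsilyl)ethynyl]cyclopentan-1-one | O=C1CC[C@@H](C#C[Si](C(C)C)(C(C)C)C(C)C)C1=[N+]=[N-]
F4 | step 5 | methyl (1R,2R)-2-[(triisopropylsilyl)ethynyl]cyclobutane-1-carboxylate | COC(=O)[C@@H]1CC[C@H]1C#C[Si](C(C)C)(C(C)C)C(C)C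
F5 | step 5 | methyl (1R,2R)-2-ethynylcyclobutane-1-carboxylate | COC(=O)[C@@H]1CC[C@H]1C#C
F6 | step 2 | racemic trimethyl{[3-[(2,2'-bithiophen-5-yl)ethynyl]cyclopent-1-en-1-yl]oxy}silane | C[Si](C)(C)OC1=CC(C#Cc2ccc(-c3cccs3)s2)CC1
F7 | step 2 | racemic 3-[(2,2'-bithiophen-5-yl)ethynyl]-2-(trifluoroacetyl)cyclopentan-1-one | O=C1CCC(C#Cc2ccc(-c3cccs3)s2)C1C(=O)C(F)(F)F
F8 | step 2 | racemic 3-[(2,2'-bithiophen-5-yl)ethynyl]-2-diazocyclopentan-1-one | O=C1CCC(C#Cc2ccc(-c3cccs3)s2)C1=[N+]=[N-]
F9 | step 2 | racemic trans methyl 2-[(2,2'-bithiophen-5-yl)ethynyl]cyclobutane-1-carboxylate (both enantiomers) | COC(=O)[C@@H]1CC[C@H]1C#Cc1ccc(-c2cccs2)s1.COC(=O)[C@H]1CC[C@@H]1C#Cc1ccc(-c2cccs2)s1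
F10 | step 2 | racemic trans 2-[(2,2'-bithiophen-5-yl)ethynyl]cyclobutane-1-carboxylic acid (both enantiomers) | OC(=O)[C@@H]1CC[C@H]1C#Cc1ccc(-c2cccs2)s1.OC(=O)[C@H]1CC[C@@H]1C#Cc1ccc(-c2cccs2)s1
F11 | step 2 | 1-phenylethylammonium (1R,2R)-2-[(2,2'-bithiophen-5-yl)ethynyl]cyclobutane-1-carboxylate (the amine, a single enantiomer, is drawn without its configuration) | CC([NH3+])c1ccccc1.[O-]C(=O)[C@@H]1CC[C@H]1C#Cc1ccc(-c2cccs2)s1
F12 | step 8 | (1R,2R)-2-[(2,2'-bithiophen-5-yl)ethynyl]cyclobutane-1-carbaldehyde | O=C[C@@H]1CC[C@H]1C#Cc1ccc(-c2cccs2)s1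
F13 | step 8 | 5-{[(1R,2R)-2-ethynylcyclobutyl]ethynyl}-2,2'-bithiophene | C#C[C@@H]1CC[C@H]1C#Cc1ccc(-c2cccs2)s1
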